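**Plan**

- Cuts. (a) The two C–O bonds at the spiro ketal carbon (ether O–C and lactone O–C) are cut, giving a cage dihydroxy acid and a pyrano-hydroxyquinone. (b) In the cage (numbered C1 carbinol bridgehead, C2 ketone, C3 prenyl-bearing ether carbon, O4, C5 Me2, C6 methine, C7 oxygenated bridgehead, C8=C9, C10) the C7–C8 and C1–C9 bonds are cut (acrylate Michael–aldol). (c) The C3–O4 and C3–CH2 bonds are cut together.
- Enabling feature. C3 is fully substituted, carries the tetrahydrofuran oxygen and an allyl-type group, and lies between the C2 ketone and C7 (a ketone before the cage closes). It is therefore C2 of a cyclohexane-1,3-dione whose C4 substituent, C6–C5(Me)2–O, holds an allyl ether oxygen that can reach it through a five-membered ring.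
- Forward order. The carbocycle comes from 2,4-dimethoxyphenol via a quinone monoketal; the tetrahydrofuranone ring and quaternary C3 arise in step 9; the bicyclo[2.2.2]octene follows by Michael–aldol closure and dehydrogenation; the pyranoquinone is made separately from 2,6-dimethoxybenzoquinone; ester formation and spirocyclisation to the 1,3-dioxan-4-one come last.
- Stereochemistry. C6 comes from a rhodium/BINAP conjugate addition, C3 from the tether in step 9, C1 and C7 from the geometry of the cage closure, and the spiro carbon with its neighbouring prenyl methine from equilibration in the last step.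

Key step: step 9

Assumption: the configuration of the target at the spiro ketal carbon and the adjacent prenyl-bearing methine is taken to be the thermodynamically preferred one, since both centres can equilibrate (reversible oxa-Michael closure, enolisation) under the conditions of the last step.

**Route**

Step 1
Reactants: 1 2,4-dimethoxyphenol
Product: 2 2,4,4-trimethoxycyclohexa-2,5-dien-1-one
Conditions: PhI(OAc)2, MeOH, 0 °C
Reagents that add atoms: methanol, CO
Why: Hypervalent-iodine oxidative dearomatisation of a para-alkoxyphenol, in which methanol captures the para position of the oxidised phenol to give the quinone monoketal.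

Step 2
Reactants: 2 2,4,4-trimethoxycyclohexa-2,5-dien-1-one; 3 isopropenylboronic acid pinacol ester
Product: 4 (S)-2,4,4-trimethoxy-5-(prop-1-en-2-yl)cyclohex-2-en-1-one
Conditions: [Rh(cod)Cl]2 (2.5 mol %), (S)-BINAP (6 mol %), KOH (0.5 equiv), 1,4-dioxane–H2O (10:1), 40 °C
Reagents that add atoms: none
Why: Rhodium-catalysed asymmetric 1,4-addition of an alkenylboron reagent (Hayashi–Miyaura reaction) to the unsubstituted enone arm of the quinone monoketal, the methoxy-bearing arm being too hindered and electron-rich to compete; the (S)-BINAP complex is expected, by the usual model for cyclohexenones, to deliver the isopropenyl group to the face that gives the (S) centre, the later cage methine C6.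

Step 3
Reactants: 4 (S)-2,4,4-trimethoxy-5-(prop-1-en-2-yl)cyclohex-2-en-1-one
Product: 5 (1S,5S)-2,4,4-trimethoxy-5-(prop-1-en-2-yl)cyclohex-2-en-1-ol (1,5-cis)
Conditions: NaBH4, CeCl3·7H2O, MeOH, −78 to −40 °C
Reagents that add atoms: none
Why: Luche reduction gives clean 1,2-reduction of the enone and, by axial hydride attack as in the carvone to cis-carveol case, the cis alcohol; this carbinol carbon becomes an enolate carbon in step 11, so its configuration does not reach the target.

Step 4
Reactants: 5 (1S,5S)-2,4,4-trimethoxy-5-(prop-1-en-2-yl)cyclohex-2-en-1-ol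
Product: 6 tert-butyl{[(1S,5S)-2,4,4-trimethoxy-5-(prop-1-en-2-yl)cyclohex-2-en-1-yl]oxy}dimethylsilane
Conditions: TBSCl, imidazole, DMF, rt
Reagents that add atoms: tert-butyldimethylsilyl chloride, CC(C)(C)[Si](C)(C)Cl
Why: Standard silylation of a secondary alcohol; a silyl ether is chosen because a benzyl or alkoxymethyl ether here would later offer the carbenoid an activated C–H bond for 1,5-insertion.

Step 5
Reactants: 6 tert-butyl{[(1S,5S)-2,4,4-trimethoxy-5-(prop-1-en-2-yl)cyclohex-2-en-1-yl]oxy}dimethylsilane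
Product: 7 2-[(1S,5S)-5-(tert-butyldimethylsilyloxy)-2,2,4-trimethoxycyclohex-3-en-1-yl]propan-2-ol
Conditions: Co(acac)2 (0.2 equiv), PhSiH3, O2 (1 atm), THF–i-PrOH, rt
Reagents that add atoms: dioxygen, O=O
Why: Mukaiyama hydration (cobalt-catalysed hydrogen-atom transfer, capture of O2, reduction by the silane) converts the exposed 1,1-disubstituted alkene into the Markovnikov tertiary alcohol, while the trisubstituted enol ether flanked by the ketal carbon is sterically shielded from the metal hydride.

Step 6
Reactants: 7 2-[(1S,5S)-5-(tert-butyldimethylsilyloxy)-2,2,4-trimethoxycyclohex-3-en-1-yl]propan-2-ol; 8 allyl bromide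
Product: 9 tert-butyl{[(1S,5S)-5-[2-(allyloxy)propan-2-yl]-2,4,4-trimethoxycyclohex-2-en-1-yl]oxy}dimethylsilane
Conditions: KH, THF, 0 °C; allyl bromide, Bu4NI (cat.), rt
Reagents that add atoms: none
Why: Williamson etherification of the tertiary potassium alkoxide with a reactive allylic halide; no base-sensitive group is present at this stage.

Step 7
Reactants: 9 tert-butyl{[(1S,5S)-5-[2-(allyloxy)propan-2-yl]-2,4,4-trimethoxycyclohex-2-en-1-yl]oxy}dimethylsilane
Product: 11 (4S,6S)-4-[2-(allyloxy)propan-2-yl]-6-(tert-butyldimethylsilyloxy)cyclohexane-1,3-dione, via vinylogous ester 10 (not isolated)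
Conditions: 1 M aq. HCl, THF, 0 °C to rt
Reagents that add atoms: water, O
Why: Acid hydrolysis first opens the ketal to vinylogous ester 10 and then hydrolyses this to the 1,3-dione, while the silyl ether (α to the carbonyl and so deactivated towards protonation) and the tertiary allyl ether should persist in dilute acid at or below room temperature.

Step 8
Reactants: 11 (4S,6S)-4-[2-(allyloxy)propan-2-yl]-6-(tert-butyldimethylsilyloxy)cyclohexane-1,3-dione
Product: 12 (4S,6S)-4-[2-(allyloxy)propan-2-yl]-6-(tert-butyldimethylsilyloxy)-2-diazocyclohexane-1,3-dione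
Conditions: 4-acetamidobenzenesulfonyl azide, Et3N, MeCN, 0 °C to rt
Reagents that add atoms: 4-acetamidobenzenesulfonyl azide, CC(=O)Nc1ccc(cc1)S(=O)(=O)N=[N+]=[N-]
Why: Regitz diazo transfer from a sulfonyl azide to the acidic C2 of the 1,3-dione; the cis diequatorial arrangement of the two ring substituents is the stable one, so the mild base cannot erode it.

Step 9
Reactants: 12 (4S,6S)-4-[2-(allyloxy)propan-2-yl]-6-(tert-butyldimethylsilyloxy)-2-diazocyclohexane-1,3-dione
Product: 14 (1S,3S,5R)-5-allyl-3-(tert-butyldimethylsilyloxy)-7,7-dimethyl-6-oxabicyclo[3.2.1]octane-4,8-dione, via oxonium ylide 13 (not isolated)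
Conditions: Rh2(OAc)4 (2 mol %), CH2Cl2, 40 °C, slow addition of 12
Reagents that add atoms: none
Why: Loss of N2 gives an electrophilic rhodium carbenoid at C2 of the dione, which is captured by the ether oxygen of the C4 side chain to give bicyclic oxonium ylide 13; the allyl group then moves from oxygen to the ylide carbon through a five-membered [2,3]-sigmatropic transition state, so the C–O and C–C bonds at the future cage C3 form in one event. The closest known reaction type is the metal-catalysed oxonium ylide formation/[2,3]-rearrangement of allyl ethers tethered to diazo ketones and diazo dicarbonyl compounds, which gives 3-furanones and bridged ethers. The tetrahydrofuranone ring closes by attack of oxygen on the carbenoid carbon in a five-membered (1,5) mode, bridging C2 and C4 of the carbocycle to a 6-oxabicyclo[3.2.1]octane; this requires the side chain to turn pseudo-axial, a conformer the ring can reach. The new quaternary stereocentre is fixed by the tether, because the oxygen can reach only the face of C2 on which the side chain sits and the allyl group is delivered to the ylide carbon with that C–O bond already in place. The step needs ylide formation to outrun C–H insertion and cyclopropanation and the [2,3] shift to outrun [1,2] and [1,4] migration; the five-membered ylide, the silyl ether (no activated C–H bond), the remoteness of the alkene from the carbenoid and the allyl migrating group should secure this.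

Step 10
Reactants: 14 (1S,3S,5R)-5-allyl-3-(tert-butyldimethylsilyloxy)-7,7-dimethyl-6-oxabicyclo[3.2.1]octane-4,8-dione; 15 2-methyl-2-butene
Product: 16 (1S,3S,5R)-3-(tert-butyldimethylsilyloxy)-7,7-dimethyl-5-(3-methylbut-2-en-1-yl)-6-oxabicyclo[3.2.1]octane-4,8-dione
Conditions: second-generation Grubbs catalyst (5 mol %), 2-methyl-2-butene (excess), CH2Cl2, 40 °C
Reagents that add atoms: none
Why: Olefin cross-metathesis of the terminal allyl group with excess 2-methyl-2-butene is a standard way of turning allyl into prenyl, and the trisubstituted product alkene does not react further.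

Step 11
Reactants: 16 (1S,3S,5R)-3-(tert-butyldimethylsilyloxy)-7,7-dimethyl-5-(3-methylbut-2-en-1-yl)-6-oxabicyclo[3.2.1]octane-4,8-dione; 17 allyl acrylate
Product: 19 allyl (1R,3R,6R,7S)-1-(tert-butyldimethylsilyloxy)-7-hydroxy-5,5-dimethyl-3-(3-methylbut-2-en-1-yl)-2-oxo-4-oxatricyclo[4.3.1.0^3,7]decane-8-carboxylate (C8 epimers), via lithium ester enolate 18 (not isolated)
Conditions: LiN(SiMe3)2, THF, −78 °C; allyl acrylate, −78 to 0 °C; aq. NH4Cl
Reagents that add atoms: none
Why: Tandem Michael addition–intramolecular aldol reaction: in the bicycle only C3–H is enolisable (the other α-carbon, C1, is a bridgehead), the enolate adds to the acrylate on the face anti to the ether bridge, and the resulting ester enolate can reach only the C8 ketone on its face turned towards C3, which closes the bicyclo[2.2.2]octane and fixes cage centres C1 and C7 by geometry.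

Step 12
Reactants: 19 allyl (1R,3R,6R,7S)-1-(tert-butyldimethylsilyloxy)-7-hydroxy-5,5-dimethyl-3-(3-methylbut-2-en-1-yl)-2-oxo-4-oxatricyclo[4.3.1.0^3,7]decane-8-carboxylate
Product: 21 allyl (1R,3R,6R,7S)-1-(tert-butyldimethylsilyloxy)-7-hydroxy-5,5-dimethyl-3-(3-methylbut-2-en-1-yl)-2-oxo-4-oxatricyclo[4.3.1.0^3,7]dec-8-ene-8-carboxylate, via selenide 20 (not isolated)
Conditions: LiN(i-Pr)2 (2.3 equiv), THF, −78 °C; PhSeBr, −78 °C; aq. NH4Cl; then NaIO4, NaHCO3, THF–H2O, rt
Reagents that add atoms: none
Why: α-Selenenylation of the β-hydroxy ester dianion followed by selenoxide syn-elimination introduces the C8=C9 double bond, the only β-hydrogens being those of the C9 methylene; periodate is the oxidant so that the prenyl group is spared.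

Step 13
Reactants: 21 allyl (1R,3R,6R,7S)-1-(tert-butyldimethylsilyloxy)-7-hydroxy-5,5-dimethyl-3-(3-methylbut-2-en-1-yl)-2-oxo-4-oxatricyclo[4.3.1.0^3,7]dec-8-ene-8-carboxylate
Product: 22 allyl (1R,3R,6R,7S)-1,7-dihydroxy-5,5-dimethyl-3-(3-methylbut-2-en-1-yl)-2-oxo-4-oxatricyclo[4.3.1.0^3,7]dec-8-ene-8-carboxylate
Conditions: HF (48% aq.), MeCN, 0 °C to rt
Reagents that add atoms: none
Why: Fluoride-mediated cleavage of the tertiary silyl ether under acidic conditions, which avoid the base-induced α-ketol rearrangement open to the free C1 hydroxy ketone.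

Step 14
Reactants: 22 allyl (1R,3R,6R,7S)-1,7-dihydroxy-5,5-dimethyl-3-(3-methylbut-2-en-1-yl)-2-oxo-4-oxatricyclo[4.3.1.0^3,7]dec-8-ene-8-carboxylate
Product: 23 (1R,3R,6R,7S)-1,7-dihydroxy-5,5-dimethyl-3-(3-methylbut-2-en-1-yl)-2-oxo-4-oxatricyclo[4.3.1.0^3,7]dec-8-ene-8-carboxylic acid
Conditions: Pd(PPh3)4 (5 mol %), dimedone, THF, rt
Reagents that add atoms: none
Why: Palladium-catalysed allyl transfer (Tsuji–Trost type deallylation) to a soft carbon acid frees the carboxylic acid under neutral conditions, avoiding hydroxide, which could attack the strained C2 ketone or add to the enoate.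

Step 15
Reactants: 24 2,6-dimethoxy-1,4-benzoquinone
Product: 25 2-hydroxy-6-methoxy-1,4-benzoquinone
Conditions: NaOH (1.1 equiv), H2O–THF, 0 °C to rt; then 1 M HCl
Reagents that add atoms: sodium hydroxide, [Na+].[OH-]
Why: Alkaline hydrolysis of a vinylogous ester by addition–elimination; the hydroxyquinone anion that forms is deactivated, so the second methoxy group stays.

Step 16
Reactants: 25 2-hydroxy-6-methoxy-1,4-benzoquinone; 26 3-methylbut-2-enal
Product: 28 7-methoxy-2,2-dimethyl-2H-chromene-5,8-dione, via alkylidene trione 27 (not isolated)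
Conditions: ethylenediammonium diacetate (10 mol %), toluene, 80 °C
Reagents that add atoms: none
Why: Formal [3+3] annulation: Knoevenagel condensation at the nucleophilic C3 of the hydroxyquinone gives alkylidene trione 27, whose oxa-6π-electrocyclisation builds the 2,2-dimethyl-2H-pyran, as in the known conversion of 2-hydroxy-1,4-quinones and enals into pyranoquinones.

Step 17
Reactants: 28 7-methoxy-2,2-dimethyl-2H-chromene-5,8-dione
Product: 29 7-hydroxy-2,2-dimethyl-2H-chromene-5,8-dione
Conditions: NaOH (1.1 equiv), H2O–THF, 0 °C to rt; then 1 M HCl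
Reagents that add atoms: sodium hydroxide, [Na+].[OH-]
Why: Hydrolysis of the remaining vinylogous methyl ester by addition–elimination at the unhindered C7, the ring oxygen at C8a belonging to a tetrasubstituted and more hindered enol ether.

Step 18
Reactants: 29 7-hydroxy-2,2-dimethyl-2H-chromene-5,8-dione; 30 prenyl bromide
Product: 31 7-hydroxy-2,2-dimethyl-6-(3-methylbut-2-en-1-yl)-2H-chromene-5,8-dione
Conditions: LiH, DMSO, rt; prenyl bromide, 45 °C
Reagents that add atoms: none
Why: C-alkylation of the lithium salt of a 2-hydroxy-1,4-quinone with prenyl bromide in DMSO (the lapachol-type prenylation), the lithium counter-ion favouring attack through carbon over oxygen.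

Step 19
Reactants: 23 (1R,3R,6R,7S)-1,7-dihydroxy-5,5-dimethyl-3-(3-methylbut-2-en-1-yl)-2-oxo-4-oxatricyclo[4.3.1.0^3,7]dec-8-ene-8-carboxylic acid; 31 7-hydroxy-2,2-dimethyl-6-(3-methylbut-2-en-1-yl)-2H-chromene-5,8-dione
Product: 32 2,2-dimethyl-6-(3-methylbut-2-en-1-yl)-5,8-dioxo-2H-chromen-7-yl ester of acid 23 (quinone enol ester)
Conditions: EDC·HCl, DMAP (0.1 equiv), CH2Cl2, 0 °C to rt
Reagents that add atoms: none
Why: Carbodiimide-mediated (Steglich-type) acylation of the acidic quinone hydroxyl gives the enol ester, the two tertiary cage hydroxyls being too hindered to be acylated.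

Step 20
Reactants: 32 quinone enol ester of acid 23
Product: 34 CNP0222516.1 (target), via spiro dienol 33 (not isolated)
Conditions: (+)-10-camphorsulfonic acid (0.2 equiv), CH2Cl2, rt
Reagents that add atoms: none
Why: Proposed new method: under acid catalysis the tertiary C7 hydroxyl should add in a 6-exo-trig oxa-Michael fashion to the acyloxy-bearing quinone carbon (β to the chromenedione C5 carbonyl and made more electrophilic by the acyloxy group), giving spiro dienol 33 whose ketonisation puts hydrogen on the prenyl-bearing carbon; the closest known reaction types are intramolecular oxa-Michael spiroketalisations onto β-alkoxy enones, acid-catalysed additions of alcohols to quinones and the acid-catalysed formation of 1,3-dioxan-4-ones from β-hydroxy acids and carbonyl compounds; both new stereocentres form reversibly (retro-oxa-Michael, enolisation) and are expected to settle with the prenyl group on the face of the lactone oxygen, away from the cage.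

**Compound list**

1 | 2,4-dimethoxyphenol | COc1ccc(O)c(OC)c1 | starting material
2 | 2,4,4-trimethoxycyclohexa-2,5-dien-1-one | COC1=CC(OC)(OC)C=CC1=O | intermediate
3 | isopropenylboronic acid pinacol ester | CC(=C)B1OC(C)(C)C(C)(C)O1 | starting material
4 | (S)-2,4,4-trimethoxy-5-(prop-1-en-2-yl)cyclohex-2-en-1-one | O=C1C(OC)=CC(OC)(OC)[C@H](C(C)=C)C1 | intermediate
5 | (1S,5S)-2,4,4-trimethoxy-5-(prop-1-en-2-yl)cyclohex-2-en-1-ol (cis) | O[C@@H]1C(OC)=CC(OC)(OC)[C@H](C(C)=C)C1 | intermediate
6 | tert-butyl{[(1S,5S)-2,4,4-trimethoxy-5-(prop-1-en-2-yl)cyclohex-2-en-1-yl]oxy}dimethylsilane | CC(C)(C)[Si](C)(C)O[C@@H]1C(OC)=CC(OC)(OC)[C@H](C(C)=C)C1 | intermediate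
7 | 2-[(1S,5S)-5-(tert-butyldimethylsilyloxy)-2,2,4-trimethoxycyclohex-3-en-1-yl]propan-2-ol | CC(C)(C)[Si](C)(C)O[C@@H]1C(OC)=CC(OC)(OC)[C@H](C(C)(C)O)C1 | intermediate
8 | allyl bromide | C=CCBr | starting material
9 | tert-butyl{[(1S,5S)-5-[2-(allyloxy)propan-2-yl]-2,4,4-trimethoxycyclohex-2-en-1-yl]oxy}dimethylsilane | CC(C)(C)[Si](C)(C)O[C@@H]1C(OC)=CC(OC)(OC)[C@H](C(C)(C)OCC=C)C1 | intermediate
10 | (4S,6S)-6-[2-(allyloxy)propan-2-yl]-4-(tert-butyldimethylsilyloxy)-3-methoxycyclohex-2-en-1-one (vinylogous ester, not isolated) | CC(C)(C)[Si](C)(C)O[C@@H]1C(OC)=CC(=O)[C@H](C(C)(C)OCC=C)C1 | intermediate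
11 | (4S,6S)-4-[2-(allyloxy)propan-2-yl]-6-(tert-butyldimethylsilyloxy)cyclohexane-1,3-dione (cis; drawn as diketo tautomer) | CC(C)(C)[Si](C)(C)O[C@@H]1C(=O)CC(=O)[C@H](C(C)(C)OCC=C)C1 | intermediate
12 | (4S,6S)-4-[2-(allyloxy)propan-2-yl]-6-(tert-butyldimethylsilyloxy)-2-diazocyclohexane-1,3-dione | CC(C)(C)[Si](C)(C)O[C@@H]1C(=O)C(=[N+]=[N-])C(=O)[C@H](C(C)(C)OCC=C)C1 | intermediate
13 | bicyclic oxonium ylide (O-allyl oxonium at the ring oxygen, carbanion between the two ketones; not isolated) | [C@H]1(O[Si](C)(C)C(C)(C)C)C[C@H]2C(C)(C)[O+](CC=C)[C-](C1=O)C2=O | intermediate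
14 | (1S,3S,5R)-5-allyl-3-(tert-butyldimethylsilyloxy)-7,7-dimethyl-6-oxabicyclo[3.2.1]octane-4,8-dione | [C@H]1(O[Si](C)(C)C(C)(C)C)C[C@H]2C(C)(C)O[C@@](CC=C)(C1=O)C2=O | intermediate
15 | 2-methyl-2-butene | CC=C(C)C | starting material
16 | (1S,3S,5R)-3-(tert-butyldimethylsilyloxy)-7,7-dimethyl-5-(3-methylbut-2-en-1-yl)-6-oxabicyclo[3.2.1]octane-4,8-dione | [C@H]1(O[Si](C)(C)C(C)(C)C)C[C@H]2C(C)(C)O[C@@](CC=C(C)C)(C1=O)C2=O | intermediate
17 | allyl acrylate | C=CC(=O)OCC=C | starting material
18 | lithium ester enolate of the C3 Michael adduct of 16 (not isolated) | [Li+].[O-]C(OCC=C)=CC[C@]1(O[Si](C)(C)C(C)(C)C)C[C@H]2C(C)(C)O[C@@](CC=C(C)C)(C1=O)C2=O | intermediate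
19 | allyl (1R,3R,6R,7S)-1-(tert-butyldimethylsilyloxy)-7-hydroxy-5,5-dimethyl-3-(3-methylbut-2-en-1-yl)-2-oxo-4-oxatricyclo[4.3.1.0^3,7]decane-8-carboxylate (C8 epimers) | C=CCOC(=O)C1C[C@]3(O[Si](C)(C)C(C)(C)C)C[C@H]4C(C)(C)O[C@@](CC=C(C)C)(C3=O)[C@@]14O | intermediate
20 | 8-(phenylselanyl) derivative of 19 (not isolated) | C=CCOC(=O)C1([Se]c2ccccc2)C[C@]3(O[Si](C)(C)C(C)(C)C)C[C@H]4C(C)(C)O[C@@](CC=C(C)C)(C3=O)[C@@]14O | intermediate
21 | allyl (1R,3R,6R,7S)-1-(tert-butyldimethylsilyloxy)-7-hydroxy-5,5-dimethyl-3-(3-methylbut-2-en-1-yl)-2-oxo-4-oxatricyclo[4.3.1.0^3,7]dec-8-ene-8-carboxylate | C=CCOC(=O)C1=C[C@]3(O[Si](C)(C)C(C)(C)C)C[C@H]4C(C)(C)O[C@@](CC=C(C)C)(C3=O)[C@@]14O | intermediate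
22 | allyl (1R,3R,6R,7S)-1,7-dihydroxy-5,5-dimethyl-3-(3-methylbut-2-en-1-yl)-2-oxo-4-oxatricyclo[4.3.1.0^3,7]dec-8-ene-8-carboxylate | C=CCOC(=O)C1=C[C@]3(O)C[C@H]4C(C)(C)O[C@@](CC=C(C)C)(C3=O)[C@@]14O | intermediate
23 | (1R,3R,6R,7S)-1,7-dihydroxy-5,5-dimethyl-3-(3-methylbut-2-en-1-yl)-2-oxo-4-oxatricyclo[4.3.1.0^3,7]dec-8-ene-8-carboxylic acid | OC(=O)C1=C[C@]3(O)C[C@H]4C(C)(C)O[C@@](CC=C(C)C)(C3=O)[C@@]14O | intermediate
24 | 2,6-dimethoxy-1,4-benzoquinone | COC1=CC(=O)C=C(OC)C1=O | starting material
25 | 2-hydroxy-6-methoxy-1,4-benzoquinone | COC1=CC(=O)C=C(O)C1=O | intermediate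
26 | 3-methylbut-2-enal | CC(C)=CC=O | starting material
27 | 6-methoxy-3-(3-methylbut-2-en-1-ylidene)cyclohex-5-ene-1,2,4-trione (not isolated) | COC1=CC(=O)C(=CC=C(C)C)C(=O)C1=O | intermediate
28 | 7-methoxy-2,2-dimethyl-2H-chromene-5,8-dione | COC1=CC(=O)C2=C(OC(C)(C)C=C2)C1=O | intermediate
29 | 7-hydroxy-2,2-dimethyl-2H-chromene-5,8-dione | OC1=CC(=O)C2=C(OC(C)(C)C=C2)C1=O | intermediate
30 | prenyl bromide (1-bromo-3-methylbut-2-ene) | CC(C)=CCBr | starting material
31 | 7-hydroxy-2,2-dimethyl-6-(3-methylbut-2-en-1-yl)-2H-chromene-5,8-dione | CC(C)=CCC1=C(O)C(=O)C2=C(C=CC(C)(C)O2)C1=O | intermediate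
32 | 2,2-dimethyl-6-(3-methylbut-2-en-1-yl)-5,8-dioxo-2H-chromen-7-yl ester of acid 23 (cage configuration as in 23) | CC(C)=CCC1=C(OC(=O)C3=C[C@]4(O)C[C@H]5C(C)(C)O[C@@](CC=C(C)C)(C4=O)[C@@]35O)C(=O)C2=C(C=CC(C)(C)O2)C1=O | intermediate
33 | spiro dienol (enol tautomer of the target at the prenyl-bearing carbon; not isolated) | CC(C)=CCC1=C(O)C2=C(OC(C)(C)C=C2)C(=O)[C@@]13OC(=O)C1=C[C@]4(O)C[C@H]5C(C)(C)O[C@@](CC=C(C)C)(C4=O)[C@@]15O3 | intermediate
34 | CNP0222516.1 (spiro 1,3-dioxan-4-one joining the cage to the prenylated pyranocyclohexenedione) | CC(C)=CC[C@H]1C(=O)C2=C(OC(C)(C)C=C2)C(=O)[C@@]12OC(=O)C1=C[C@]3(O)C[C@H]4C(C)(C)O[C@@](CC=C(C)C)(C3=O)[C@@]14O2 | target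

**Step count**

Total: 20 steps. Longest linear sequence: 16 steps (steps 1–14, 19 and 20); the quinone branch is steps 15–18.

**Steps most likely to fail**

1. Step 20. The tertiary hydroxyl may add too slowly to the enol ester carbon, the ring-closed form may not be favoured at equilibrium, equilibration may settle on the other arrangement at the spiro carbon, or the activated ester may be cleaved by traces of water. The fallback sets out from 21 and 31 and returns at 34; it reverses the order of the two C–O bond formations so that the hindered oxygen is used as an alkoxide under irreversible conditions. Hydroxyquinone 31 is converted with oxalyl chloride and catalytic DMF into the vinylogous acid chloride 7-chloro-2,2-dimethyl-6-(3-methylbut-2-en-1-yl)-2H-chromene-5,8-dione F1. The potassium alkoxide of 21 (KN(SiMe3)2, THF, −78 °C) displaces chloride by addition–elimination to give the tert-alkyl quinonyl ether allyl ester F2. Allyl transfer to dimedone with Pd(PPh3)4 frees the quinonyl ether acid F3. Acid-catalysed addition of the carboxyl group to the alkoxy-bearing quinone carbon, the intramolecular form of the known addition of carboxylic acids to enol ethers, closes the lactone to the silylated target F4, and HF in MeCN gives 34.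

2. Step 9. The carbenoid may be diverted into C–H insertion next to the ether oxygen, [1,2]- or [1,4]-allyl migration, fragmentation of the ylide with loss of the tertiary ether, or dimerisation, because the side chain must first turn pseudo-axial against the cis silyloxy group. The fallback sets out from 7 and returns at 14; it makes the two bonds to the quaternary carbon one after the other by polar chemistry. Acid hydrolysis of 7 (as in step 7) gives (4S,6S)-6-(tert-butyldimethylsilyloxy)-4-(2-hydroxypropan-2-yl)cyclohexane-1,3-dione F5. Palladium-catalysed C-allylation (Tsuji–Trost reaction, allyl acetate, Pd(PPh3)4) gives its 2-allyl derivative F6. Oxidative α-etherification with PhI(OAc)2 (hypervalent-iodine activation of the enol and displacement by the tethered tertiary hydroxyl) then closes the tetrahydrofuranone ring to 14, with the same tether-controlled configuration.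

3. Step 11. The hindered α-silyloxy enolate may add sluggishly to the acrylate, the acrylate may oligomerise, or the ester enolate may be quenched before the aldol closure. The fallback sets out from 16 and returns at 19; it separates the two bond formations and uses Lewis-acid instead of anionic conditions for the first. The enolate of 16 is trapped with Me3SiCl as the trimethylsilyl enol ether F7. Mukaiyama–Michael addition of F7 to allyl acrylate under HNTf2 catalysis gives the keto ester F8. Deprotonation of the ester with LiN(SiMe3)2 at −78 °C, the ketones now having no enolisable hydrogen, then effects the aldol closure to 19.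

**Further compounds**

F1 | step 20 | 7-chloro-2,2-dimethyl-6-(3-methylbut-2-en-1-yl)-2H-chromene-5,8-dione | CC(C)=CCC1=C(Cl)C(=O)C2=C(C=CC(C)(C)O2)C1=O
F2 | step 20 | allyl ester 21 etherified at the C7 oxygen with the 2,2-dimethyl-6-prenyl-5,8-dioxo-2H-chromen-7-yl group | C=CCOC(=O)C1=C[C@]3(O[Si](C)(C)C(C)(C)C)C[C@H]4C(C)(C)O[C@@](CC=C(C)C)(C3=O)[C@@]14OC5=C(CC=C(C)C)C(=O)C6=C(OC(C)(C)C=C6)C5=O
F3 | step 20 | carboxylic acid corresponding to F2 | OC(=O)C1=C[C@]3(O[Si](C)(C)C(C)(C)C)C[C@H]4C(C)(C)O[C@@](CC=C(C)C)(C3=O)[C@@]14OC5=C(CC=C(C)C)C(=O)C6=C(OC(C)(C)C=C6)C5=O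
F4 | step 20 | tert-butyldimethylsilyl ether of the target at the cage C1 hydroxyl | CC(C)=CC[C@H]1C(=O)C2=C(OC(C)(C)C=C2)C(=O)[C@@]12OC(=O)C1=C[C@]3(O[Si](C)(C)C(C)(C)C)C[C@H]4C(C)(C)O[C@@](CC=C(C)C)(C3=O)[C@@]14O2
F5 | step 9 | (4S,6S)-6-(tert-butyldimethylsilyloxy)-4-(2-hydroxypropan-2-yl)cyclohexane-1,3-dione | CC(C)(C)[Si](C)(C)O[C@@H]1C(=O)CC(=O)[C@H](C(C)(C)O)C1
F6 | step 9 | (4S,6S)-2-allyl-6-(tert-butyldimethylsilyloxy)-4-(2-hydroxypropan-2-yl)cyclohexane-1,3-dione | CC(C)(C)[Si](C)(C)O[C@@H]1C(=O)C(CC=C)C(=O)[C@H](C(C)(C)O)C1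
F7 | step 11 | trimethylsilyl enol ether of 16 (C3=C4 enol ether) | C1(O[Si](C)(C)C(C)(C)C)=C(O[Si](C)(C)C)[C@]2(CC=C(C)C)OC(C)(C)[C@H](C1)C2=O
F8 | step 11 | allyl 3-[(1S,3S,5R)-3-(tert-butyldimethylsilyloxy)-7,7-dimethyl-5-(3-methylbut-2-en-1-yl)-4,8-dioxo-6-oxabicyclo[3.2.1]octan-3-yl]propanoate | C=CCOC(=O)CC[C@]1(O[Si](C)(C)C(C)(C)C)C[C@H]2C(C)(C)O[C@@](CC=C(C)C)(C1=O)C2=O
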